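**Assumption:** the target is achiral (no stereocentres), so there is no configuration to set. The sulfate is delivered as the free hydrogen sulfate as drawn, and is best stored as its ammonium salt.

## Retrosynthetic overview

1. Target 13 ⇐ flavone 12 by one reductive operation that removes two PMB ethers and the trichloroethyl (TCE) sulfate ester.
2. 12 ⇐ aryl ynoate 10: the C4–C4a bond comes from a photo-Fries rearrangement (caged aryloxyl/acyl radical pair), then 6-endo-dig O1–C2 closure. The pyranone C ring is the only ring made, and it is made last; the A and B benzene rings are bought.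
3. 10 ⇐ phenol 5 + arylpropiolic acid 9 (ester bond).
4. 5 ⇐ resorcinol 1: PMB protection, C2 lithiation/oxidation/methylation (the 6-OMe), then Ir C–H borylation/oxidation at C5 (the future O1).
5. 9 ⇐ 4-iodophenol 6 (sulfated as the TCE ester) + propiolic acid 8 (Sonogashira).

## Route

Step 1
Reactants: 1 resorcinol
Product: 2, 1,3-bis[(4-methoxybenzyl)oxy]benzene
Conditions: PMBCl (2.2 equiv), K2CO3, TBAI (cat.), DMF, 60 °C
Reagents that add atoms: 4-methoxybenzyl chloride, COc1ccc(CCl)cc1
Why: Double Williamson etherification of the two phenols; PMB is chosen because every C–H on its ring is ortho to a substituent (matters in step 4) and it is hydrogenolysable (step 9).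

Step 2
Reactants: 2, 1,3-bis[(4-methoxybenzyl)oxy]benzene
Product: 3, 2,6-bis[(4-methoxybenzyl)oxy]phenol
Conditions: n-BuLi (1.15 equiv), THF, 0 °C → rt; B(OMe)3, −78 °C → rt; then 30% H2O2, aq NaOH, 0 °C
Reagents that add atoms: hydrogen peroxide, OO (supplies the new phenolic O)
Why: Directed ortho-metalation at the doubly activated C2–H between the two ether oxygens (faster than benzylic deprotonation at 0 °C), borate formation and oxidative C–B → C–O conversion.

Step 3
Reactants: 3, 2,6-bis[(4-methoxybenzyl)oxy]phenol
Product: 4, 2-methoxy-1,3-bis[(4-methoxybenzyl)oxy]benzene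
Conditions: MeI, K2CO3, DMF, rt
Reagents that add atoms: iodomethane, CI
Why: Simple phenoxide O-methylation (Williamson) installs the future 6-OMe.

Step 4
Reactants: 4, 2-methoxy-1,3-bis[(4-methoxybenzyl)oxy]benzene
Product: 5, 4-methoxy-3,5-bis[(4-methoxybenzyl)oxy]phenol
Conditions: [Ir(OMe)(cod)]2 (1.5 mol%), dtbpy (3 mol%), B2pin2 (0.6 equiv), THF, 80 °C; then aq H2O2, NaOH, 0 °C → rt (one pot)
Reagents that add atoms: hydrogen peroxide, OO
Why: Sterically controlled Ir-catalysed C–H borylation occurs at C5, the only C–H in the molecule with no ortho substituent (all PMB C–H bonds are ortho-flanked), and the boronate is oxidised in situ to the phenol that becomes O1.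

Step 5
Reactants: 6, 4-iodophenol
Product: 7, 4-iodophenyl 2,2,2-trichloroethyl sulfate
Conditions: Cl3CCH2OSO2Cl (1.2 equiv), Et3N, DMAP, THF, 0 °C → rt
Reagents that add atoms: 2,2,2-trichloroethyl chlorosulfate, ClS(=O)(=O)OCC(Cl)(Cl)Cl
Why: O-sulfonylation of the phenol installs the 4'-sulfate at the outset as a neutral, acid-stable, reductively cleavable TCE diester, so no late-stage regioselective sulfation is needed.

Step 6
Reactants: 7, 4-iodophenyl 2,2,2-trichloroethyl sulfate; 8, propiolic acid
Product: 9, 3-{4-[(2,2,2-trichloroethoxy)sulfonyloxy]phenyl}prop-2-ynoic acid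
Conditions: Pd(PPh3)2Cl2 (3 mol%), CuI (5 mol%), Et3N (3 equiv), THF, rt, Ar
Reagents that add atoms: none (both partners are listed reactants)
Why: Sonogashira coupling at the aryl iodide (far more reactive than the aryl sulfate C–O bond) with propiolic acid as its ammonium salt; room temperature and a tertiary amine avoid Cu-promoted decarboxylation and base-induced HCl loss from the TCE group.

Step 7
Reactants: 5, 4-methoxy-3,5-bis[(4-methoxybenzyl)oxy]phenol; 9, the arylpropiolic acid
Product: 10, 4-methoxy-3,5-bis[(4-methoxybenzyl)oxy]phenyl 3-{4-[(2,2,2-trichloroethoxy)sulfonyloxy]phenyl}prop-2-ynoate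
Conditions: DCC (1.1 equiv), DMAP (10 mol%), CH2Cl2, 0 °C → rt
Reagents that add atoms: none
Why: Steglich esterification of the unhindered phenol OH (both ortho positions are H) tethers all 16 skeletal carbons through the oxygen that will become O1.

Step 8
Reactants: 10, the aryl arylpropiolate
Product: 12, 6-methoxy-5,7-bis[(4-methoxybenzyl)oxy]-2-{4-[(2,2,2-trichloroethoxy)sulfonyloxy]phenyl}-4H-chromen-4-one, formed via 11, 1-{2-hydroxy-5-methoxy-4,6-bis[(4-methoxybenzyl)oxy]phenyl}-3-{4-[(2,2,2-trichloroethoxy)sulfonyloxy]phenyl}prop-2-yn-1-one (not isolated)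
Conditions: hν (254 nm, quartz; or 300 nm), degassed MeCN (5 mM), rt, to about 85% conversion; then DMAP (0.3 equiv), 40 °C, same pot
Reagents that add atoms: none (two isomerisations)
Why: Photo-Fries rearrangement: the excited ester homolyses at ArO–C(O) and the caged aryloxyl/alkynoyl radical pair recombines at an ortho carbon (the two are equivalent; para is blocked by OMe) to form C4–C4a and give ynone 11, which DMAP closes by 6-endo-dig oxa-Michael addition through the only free phenol, fixing the 5,6,7-oxygenation pattern.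

Step 9
Reactants: 12, the protected flavone
Product: 13, hispidulin 4'-sulfate, 4-(5,7-dihydroxy-6-methoxy-4-oxo-4H-chromen-2-yl)phenyl hydrogen sulfate
Conditions: 10% Pd/C, HCO2NH4 (10 equiv), MeOH–THF, rt (monitor, stop at full conversion); then Dowex 50W (H+), 0 °C, lyophilise
Reagents that add atoms: none
Why: Catalytic transfer hydrogenolysis cleaves both PMB ethers and reductively fragments the TCE ester (C–Cl reduction, β-elimination) to the aryl sulfate monoester, which survives these neutral conditions; brief H+ exchange gives the acid form.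

## Compound list

1 | resorcinol | Oc1cccc(O)c1 | starting material
2 | 1,3-bis[(4-methoxybenzyl)oxy]benzene | COc1ccc(COc2cccc(OCc3ccc(OC)cc3)c2)cc1 | intermediate
3 | 2,6-bis[(4-methoxybenzyl)oxy]phenol | COc1ccc(COc2cccc(OCc3ccc(OC)cc3)c2O)cc1 | intermediate
4 | 2-methoxy-1,3-bis[(4-methoxybenzyl)oxy]benzene | COc1ccc(COc2cccc(OCc3ccc(OC)cc3)c2OC)cc1 | intermediate
5 | 4-methoxy-3,5-bis[(4-methoxybenzyl)oxy]phenol | COc1ccc(COc2cc(O)cc(OCc3ccc(OC)cc3)c2OC)cc1 | intermediate
6 | 4-iodophenol | Oc1ccc(I)cc1 | starting material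
7 | 4-iodophenyl 2,2,2-trichloroethyl sulfate | ClC(Cl)(Cl)COS(=O)(=O)Oc1ccc(I)cc1 | intermediate
8 | propiolic acid | C#CC(=O)O | starting material
9 | 3-{4-[(2,2,2-trichloroethoxy)sulfonyloxy]phenyl}prop-2-ynoic acid | OC(=O)C#Cc1ccc(OS(=O)(=O)OCC(Cl)(Cl)Cl)cc1 | intermediate
10 | 4-methoxy-3,5-bis[(4-methoxybenzyl)oxy]phenyl 3-{4-[(2,2,2-trichloroethoxy)sulfonyloxy]phenyl}prop-2-ynoate | COc1ccc(COc2cc(OC(=O)C#Cc3ccc(OS(=O)(=O)OCC(Cl)(Cl)Cl)cc3)cc(OCc3ccc(OC)cc3)c2OC)cc1 | intermediate
11 | 1-{2-hydroxy-5-methoxy-4,6-bis[(4-methoxybenzyl)oxy]phenyl}-3-{4-[(2,2,2-trichloroethoxy)sulfonyloxy]phenyl}prop-2-yn-1-one | COc1ccc(COc2cc(O)c(C(=O)C#Cc3ccc(OS(=O)(=O)OCC(Cl)(Cl)Cl)cc3)c(OCc3ccc(OC)cc3)c2OC)cc1 | intermediate (not isolated)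
12 | 6-methoxy-5,7-bis[(4-methoxybenzyl)oxy]-2-{4-[(2,2,2-trichloroethoxy)sulfonyloxy]phenyl}-4H-chromen-4-one | COc1c(OCc2ccc(OC)cc2)cc2oc(-c3ccc(OS(=O)(=O)OCC(Cl)(Cl)Cl)cc3)cc(=O)c2c1OCc1ccc(OC)cc1 | intermediate
13 | hispidulin 4'-sulfate | COc1c(O)cc2oc(-c3ccc(OS(=O)(=O)O)cc3)cc(=O)c2c1O | target

## Step count and risks

Total steps: 9. Longest linear sequence: 7 (steps 1, 2, 3, 4, 7, 8, 9); steps 5 and 6 form the convergent branch.

Steps most likely to fail:

1. **Step 8 (photo-Fries/cyclisation).** Cage recombination may be inefficient (phenol 5 is the escape product and can be recycled through step 7), the PMB ethers or the sulfate diester may undergo competing photochemistry, or some 5-exo aurone may form. Fallback: make the (E)-cinnamate analogue instead (Heck of 7 with acrylic acid, esterify with 5), run the photo-Fries to the 2'-hydroxychalcone, and close and oxidise with I2/DMSO to the same flavone 12.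
2. **Step 9 (global transfer hydrogenolysis).** The C2=C3 bond may be over-reduced or the hindered 5-O-PMB may cleave incompletely. Fallback: a non-hydrogenative two-stage endgame, TFA/anisole to remove the PMB ethers (the TCE sulfate diester is acid-stable), then Zn/HCO2NH4 in MeOH to cleave the TCE group.
3. **Step 6 (Sonogashira with free propiolic acid).** Decarboxylation or Glaser coupling may compete, or the base may eliminate HCl from the TCE group. Fallback: couple 7 with trimethylsilylacetylene, then install the acid by CsF-mediated desilylative carboxylation with CO2 to reach 9.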